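**Retrosynthetic overview**
1. The C13–OH bond is cut last. It is formed by exo-face O2 capture of the C13 tertiary radical, which arises from either C13 epimer of the carbinol (stereoconvergent key step).
2. The C6–OAc bond comes from α-epoxidation of the Δ6 enol acetate, followed by a 1,2-acyloxy shift with inversion to give the axial 6β-acetate.
3. The cyclopentane and cyclobutane are opened together by an intramolecular enone–olefin [2+2] of a 13-silyloxylabda-8,14-dien-7-one.
4. C7=O comes from allylic oxidation of a Δ8 olefin, and the vinyl carbinol from vinyl Grignard addition to the C13 methyl ketone.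
5. Rings A/B (C5, C10) come intact from (−)-sclareol. The five- and four-membered rings then form in one photochemical step.

Assumption: labdane numbering is used, and α is the face opposite the C10 methyl. Compounds 6–14 are handled as ca. 1:1 C13 epimer mixtures, so their SMILES carry no descriptor at C13.

**Step 1**
Reactants: 1 (−)-sclareol
Product: 2 8α-hydroxy-14,15-dinorlabdan-13-one
Conditions: KMnO4 (4 equiv), acetone–H2O, 0 °C → rt
Reagents that add atoms: none
Why: Permanganate oxidative cleavage of the tertiary vinyl carbinol (dihydroxylation, glycol cleavage, decarboxylation of the α-hydroxy acid) removes C14/C15 and turns C13–OH into the methyl ketone without touching C5, C8, C9 or C10.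

**Step 2**
Reactants: 2 8α-hydroxy-14,15-dinorlabdan-13-one
Product: 3 14,15-dinorlabd-8-en-13-one
Conditions: PPh3, I2, CH2Cl2, rt
Reagents that add atoms: none
Why: E1-type Zaitsev dehydration of the 8α-alcohol through its alkoxyphosphonium salt, with HI equilibrating the alkene isomers, funnels the material into the tetrasubstituted Δ8(9) olefin under acidic conditions that the original vinyl carbinol side chain would not survive.

**Step 3**
Reactants: 3 14,15-dinorlabd-8-en-13-one
Product: 4 14,15-dinorlabd-8-ene-7,13-dione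
Conditions: CrO3, 3,5-dimethylpyrazole, CH2Cl2, −20 °C
Reagents that add atoms: chromium trioxide O=[Cr](=O)=O
Why: Cr(VI) allylic oxidation (CrO3–dimethylpyrazole) attacks C7, the least hindered allylic methylene (C11 is shielded by C1 and the C10 methyl), and forms the C7=O bond of the enone chromophore.

**Step 4**
Reactants: 4 14,15-dinorlabd-8-ene-7,13-dione; 5 vinylmagnesium bromide
Product: 7 (13RS)-13-(triethylsilyloxy)labda-8,14-dien-7-one, via bromomagnesium alkoxide 6 (not isolated)
Conditions: 5 (1.1 equiv), THF, −78 °C; then TESOTf, −78 → 0 °C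
Reagents that add atoms: vinylmagnesium bromide C=C[Mg]Br; triethylsilyl trifluoromethanesulfonate CC[Si](CC)(CC)OS(=O)(=O)C(F)(F)F
Why: Grignard 1,2-addition is chemoselective for the open methyl ketone over the conjugated tetrasubstituted C7 ketone and the alkoxide is silylated in the flask, while the absent facial bias at C13 (ca. 1:1) is accepted because C13 is reset in step 8.

**Step 5**
Reactants: 7 (13RS)-13-(triethylsilyloxy)labda-8,14-dien-7-one
Product: 8 (13RS)-13-(triethylsilyloxy)-8α,15:9α,14-dicyclolabdan-7-one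
Conditions: hν (365 nm), degassed hexane (5 mM), rt
Reagents that add atoms: none
Why: In this intramolecular enone–olefin [2+2] photocycloaddition (rule of five, C9–C14 then C8–C15) the tethered vinyl group adds to the α face opposite the axial C10 methyl, which sets C8 (17-Me β), C9 (C11 β) and, through the obligatory cis-bicyclo[3.2.0]heptane fusion, C14 (H cis to C10).

**Step 6**
Reactants: 8 (13RS)-13-(triethylsilyloxy)-8α,15:9α,14-dicyclolabdan-7-one
Product: 10 (13RS)-7-acetoxy-13-(triethylsilyloxy)-8α,15:9α,14-dicyclolabd-6-ene, via potassium enolate 9 (not isolated)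
Conditions: KHMDS, THF, −78 → −20 °C; Ac2O, −78 °C
Reagents that add atoms: acetic anhydride CC(=O)OC(C)=O
Why: C8 is quaternary, so enolisation can only go towards C6, and the hard potassium enolate is O-acylated by the anhydride (enol ester formation).

**Step 7**
Reactants: 10 (13RS)-7-acetoxy-13-(triethylsilyloxy)-8α,15:9α,14-dicyclolabd-6-ene
Product: 13 (13RS)-6β-acetoxy-13-hydroxy-8α,15:9α,14-dicyclolabdan-7-one, via epoxy acetate 11 (not isolated), via silylated acetoxy ketone 12 (not isolated)
Conditions: DMDO, acetone–CH2Cl2, 0 °C; evaporate; PhMe, 110 °C; then HF·pyridine, THF, 0 °C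
Reagents that add atoms: dimethyldioxirane CC1(C)OO1
Why: Dioxirane epoxidation takes the α face (the β face is closed by the C17, C19 and C20 methyls) and the thermal enol ester epoxide rearrangement moves the 7β-acetoxy group to C6 in an intramolecular 1,2-acyloxy shift with inversion, which forms the C6–O bond as the axial 6β-acetate before HF removes the silyl group.

**Step 8**
Reactants: 13 (13RS)-6β-acetoxy-13-hydroxy-8α,15:9α,14-dicyclolabdan-7-one
Product: 16 (13S)-6β-acetoxy-13-hydroxy-8α,15:9α,14-dicyclolabdan-7-one (CNP0330581.1), via benzoxazoline adduct 14 (not isolated), via tertiary hydroperoxide 15 (not isolated)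
Conditions: 5,7-di-tert-butyl-3-phenylbenzoxazolium BF4, pyridine, MTBE, rt; then [Ir(ppy)2(dtbbpy)]PF6 (1 mol %), quinuclidine (20 mol %), air, MeCN, 450 nm, 0 °C; then PPh3
Reagents that add atoms: dioxygen O=O
Why: Proposed new method: deoxygenative re-hydroxylation of a tertiary alcohol, in which the alcohol condenses with the benzoxazolium salt to the 2-alkoxybenzoxazoline 14, excited Ir(III) oxidises its anilinic nitrogen, quinuclidine removes C2–H and β-scission of the old C13–O bond (driven by carbamate C=O formation) releases from both epimers the same planar C13 radical, which O2 traps (about 10^6 s^-1 or more in air-saturated solvent against roughly 10^3–10^4 s^-1 for cyclobutylcarbinyl ring opening) on the convex exo face cis to H-14 because the endo lobe is blocked by the inward C15–H, so the new C13–O bond is 13S; Ir(II) reduces the peroxyl radical to 15, PPh3 cleaves O–O with retention, and no C13 cation (which would expand the cyclobutane) is formed; the closest known reaction types are the benzoxazolium (NHC)-mediated photoredox deoxygenation of alcohols, so far used for C–C coupling only, and aerobic trapping of tertiary radicals as in the Mukaiyama hydration.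

**Compound list**
1 | (−)-sclareol, (13R)-labd-14-ene-8α,13-diol | C[C@]12CCCC([C@@H]1CC[C@@]([C@@H]2CC[C@](C)(C=C)O)(C)O)(C)C | starting material
2 | 8α-hydroxy-14,15-dinorlabdan-13-one | C[C@]12CCCC([C@@H]1CC[C@@]([C@@H]2CCC(C)=O)(C)O)(C)C | intermediate
3 | 14,15-dinorlabd-8-en-13-one | C[C@]12CCCC([C@@H]1CCC(C)=C2CCC(C)=O)(C)C | intermediate
4 | 14,15-dinorlabd-8-ene-7,13-dione | C[C@]12CCCC([C@@H]1CC(=O)C(C)=C2CCC(C)=O)(C)C | intermediate
5 | vinylmagnesium bromide | C=C[Mg]Br | starting material
6 | bromomagnesium (13RS)-7-oxolabda-8,14-dien-13-olate | C[C@]12CCCC([C@@H]1CC(=O)C(C)=C2CCC(C)(C=C)O[Mg]Br)(C)C | intermediate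
7 | (13RS)-13-(triethylsilyloxy)labda-8,14-dien-7-one | C[C@]12CCCC([C@@H]1CC(=O)C(C)=C2CCC(C)(C=C)O[Si](CC)(CC)CC)(C)C | intermediate
8 | (13RS)-13-(triethylsilyloxy)-8α,15:9α,14-dicyclolabdan-7-one (cyclobutane C8–C9–C14–C15 on the α face; cyclopentane C9–C11–C12–C13–C14; 17-Me β; H-14 cis to C10) | C1C(=O)[C@@]2(C)C[C@H]3[C@@]2(CCC3(C)O[Si](CC)(CC)CC)[C@@]2(C)CCCC(C)(C)[C@H]12 | intermediate
9 | potassium Δ6-enolate of 8 | C1=C([O-])[C@@]2(C)C[C@H]3[C@@]2(CCC3(C)O[Si](CC)(CC)CC)[C@@]2(C)CCCC(C)(C)[C@H]12.[K+] | intermediate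
10 | (13RS)-7-acetoxy-13-(triethylsilyloxy)-8α,15:9α,14-dicyclolabd-6-ene | C1=C(OC(C)=O)[C@@]2(C)C[C@H]3[C@@]2(CCC3(C)O[Si](CC)(CC)CC)[C@@]2(C)CCCC(C)(C)[C@H]12 | intermediate
11 | (13RS)-7β-acetoxy-6α,7α-epoxy-13-(triethylsilyloxy)-8α,15:9α,14-dicyclolabdane | O4[C@H]1[C@]4(OC(C)=O)[C@@]2(C)C[C@H]3[C@@]2(CCC3(C)O[Si](CC)(CC)CC)[C@@]2(C)CCCC(C)(C)[C@H]12 | intermediate
12 | (13RS)-6β-acetoxy-13-(triethylsilyloxy)-8α,15:9α,14-dicyclolabdan-7-one | CC(=O)O[C@@H]1C(=O)[C@@]2(C)C[C@H]3[C@@]2(CCC3(C)O[Si](CC)(CC)CC)[C@@]2(C)CCCC(C)(C)[C@H]12 | intermediate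
13 | (13RS)-6β-acetoxy-13-hydroxy-8α,15:9α,14-dicyclolabdan-7-one (ca. 1:1 mixture of 16 and its 13-epimer) | CC(=O)O[C@@H]1C(=O)[C@@]2(C)C[C@H]3[C@@]2(CCC3(C)O)[C@@]2(C)CCCC(C)(C)[C@H]12 | intermediate
14 | 13-O-(5,7-di-tert-butyl-3-phenyl-2,3-dihydrobenzoxazol-2-yl) derivative of 13 | CC(=O)O[C@@H]1C(=O)[C@@]2(C)C[C@H]3[C@@]2(CCC3(C)OC4Oc5c(cc(cc5C(C)(C)C)C(C)(C)C)N4c4ccccc4)[C@@]2(C)CCCC(C)(C)[C@H]12 | intermediate
15 | (13S)-6β-acetoxy-13-hydroperoxy-8α,15:9α,14-dicyclolabdan-7-one | CC(=O)O[C@@H]1C(=O)[C@@]2(C)C[C@H]3[C@@]2(CC[C@]3(C)OO)[C@@]2(C)CCCC(C)(C)[C@H]12 | intermediate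
16 | (13S)-6β-acetoxy-13-hydroxy-8α,15:9α,14-dicyclolabdan-7-one (CNP0330581.1) | CC(=O)O[C@@H]1C(=O)[C@@]2(C)C[C@H]3[C@@]2(CC[C@]3(C)O)[C@@]2(C)CCCC(C)(C)[C@H]12 | target

**Total step count:** 8. **Longest linear sequence:** 8 (from 1).

**Three steps most likely to fail**

Step 8 (the proposed new step).
- Adduct formation may be slow on the hindered endo alcohol.
- O2 may quench the photocatalyst or intercept the α-amino radical before β-scission.
- Peroxyl self-reaction may give alkoxy radicals that fragment.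
- The fallback uses known chemistry, sets out from 13 and comes back at 15 and then 16. Burgess reagent (PhMe, 70 °C, syn-elimination without a free cation) gives the exocyclic 13(16)-alkene F1 together with the endocyclic 12-ene F2. Both are taken unseparated through a Mukaiyama hydration (Co(acac)2 or Mn(dpm)3, PhSiH3, O2, i-PrOH). This passes through the same C13 radical, gives hydroperoxide 15 from the exo face and, after PPh3, 16.

Step 7.
- Traces of acid can divert the epoxy acetate into the retention pathway, which gives the 6α-acetate.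
- The crowded 6β site may also slow the shift.
- The fallback changes the C6–O logic to an intermolecular epoxide opening. It sets out from enolate 9 (made from 8 as in step 6) and comes back at 12.
- Trapping with PhNTf2 gives the enol triflate F3, and Pd-catalysed formate reduction (Pd(OAc)2, PPh3, HCO2H, Bu3N) gives the Δ6-alkene F4. mCPBA then gives the 6α,7α-epoxide F5.
- Trans-diaxial (Fürst–Plattner) opening with buffered acetic acid delivers acetate to C6 from the β face and gives the 6β-acetoxy-7α-alcohol F6. Dess–Martin oxidation gives 12, which enters the HF stage of step 7.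

Step 5.
- The tetrasubstituted enone and the bulky C13 centre next to the vinyl group may slow ring closure.
- The 1,4-biradical may then disproportionate.
- The fallback replaces the alkene partner by a slimmer alkyne. It sets out from 4 and comes back at 8.
- Ethynylmagnesium bromide gives the bromomagnesium propargylic alkoxide F7, and TESOTf gives the propargylic silyl ether F8. Enone–alkyne [2+2] photocycloaddition then gives the cyclobutene F9.
- Hydrogenation (H2, Pd/C) from the convex face installs H-14 cis to C10 and gives 8.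

**Further compounds**
F1 | step 8 | 6β-acetoxy-8α,15:9α,14-dicyclolabd-13(16)-en-7-one | CC(=O)O[C@@H]1C(=O)[C@@]2(C)C[C@H]3[C@@]2(CCC3=C)[C@@]2(C)CCCC(C)(C)[C@H]12
F2 | step 8 | 6β-acetoxy-8α,15:9α,14-dicyclolabd-12-en-7-one | CC(=O)O[C@@H]1C(=O)[C@@]2(C)C[C@H]3[C@@]2(CC=C3C)[C@@]2(C)CCCC(C)(C)[C@H]12
F3 | step 7 | (13RS)-13-(triethylsilyloxy)-8α,15:9α,14-dicyclolabd-6-en-7-yl trifluoromethanesulfonate | C1=C(OS(=O)(=O)C(F)(F)F)[C@@]2(C)C[C@H]3[C@@]2(CCC3(C)O[Si](CC)(CC)CC)[C@@]2(C)CCCC(C)(C)[C@H]12
F4 | step 7 | (13RS)-13-(triethylsilyloxy)-8α,15:9α,14-dicyclolabd-6-ene | C1=C[C@@]2(C)C[C@H]3[C@@]2(CCC3(C)O[Si](CC)(CC)CC)[C@@]2(C)CCCC(C)(C)[C@H]12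
F5 | step 7 | (13RS)-6α,7α-epoxy-13-(triethylsilyloxy)-8α,15:9α,14-dicyclolabdane | O4[C@H]1[C@@H]4[C@@]2(C)C[C@H]3[C@@]2(CCC3(C)O[Si](CC)(CC)CC)[C@@]2(C)CCCC(C)(C)[C@H]12
F6 | step 7 | (13RS)-6β-acetoxy-13-(triethylsilyloxy)-8α,15:9α,14-dicyclolabdan-7α-ol | CC(=O)O[C@@H]1[C@@H](O)[C@@]2(C)C[C@H]3[C@@]2(CCC3(C)O[Si](CC)(CC)CC)[C@@]2(C)CCCC(C)(C)[C@H]12
F7 | step 5 | bromomagnesium (13RS)-7-oxolabd-8-en-14-yn-13-olate | C[C@]12CCCC([C@@H]1CC(=O)C(C)=C2CCC(C)(C#C)O[Mg]Br)(C)C
F8 | step 5 | (13RS)-13-(triethylsilyloxy)labd-8-en-14-yn-7-one | C[C@]12CCCC([C@@H]1CC(=O)C(C)=C2CCC(C)(C#C)O[Si](CC)(CC)CC)(C)C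
F9 | step 5 | (13RS)-13-(triethylsilyloxy)-8α,15:9α,14-dicyclolabd-14-en-7-one | C1C(=O)[C@@]2(C)C=C3[C@@]2(CCC3(C)O[Si](CC)(CC)CC)[C@@]2(C)CCCC(C)(C)[C@H]12
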